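The depside ester is disconnected at the bond between the ester oxygen and C4 of ring B, not at the doubly ortho-substituted ring A carbonyl. One copper-mediated Chan-Lam coupling joins the carboxylate oxygen of 2,4-dimethoxy-6-pentylbenzoic acid to an arylboronic acid and delivers the complete, protected framework. The step exploits the position of the depside oxygen on ring B. C4 is flanked by the unsubstituted carbons C3 and C5, so C4-H is the one ring B C-H free of ortho substituents, and a sterically governed iridium borylation marks it. The precursor is the C4 boronic acid of tert-butyl 2-(methoxymethoxy)-6-pentylbenzoate. One acid treatment then unmasks the target.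

Key step: step 7

Remark: ring B is numbered from its carboxyl carbon (C1, with OH at C2, the depside oxygen at C4 and pentyl at C6); the target has no stereocentre, so no step has to control configuration.

Step 1
Reactants: 1 2-hydroxy-6-methylbenzoic acid
Product: 2 tert-butyl 2-hydroxy-6-methylbenzoate
Conditions: Me2NCH(OtBu)2 (3 equiv), toluene, 80 °C
Reagents that add atoms: N,N-dimethylformamide di-tert-butyl acetal, CN(C)C(OC(C)(C)C)OC(C)(C)C
Why: Alkylative esterification with a formamide acetal: the acid protonates the acetal and the carboxylate oxygen then takes up the tert-butyl group from the resulting alkoxyiminium ion, so the hindered carbonyl carbon is never attacked and the hydrogen-bonded, far less acidic phenol should stay free.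

Step 2
Reactants: 2 tert-butyl 2-hydroxy-6-methylbenzoate
Product: 3 tert-butyl 2-(methoxymethoxy)-6-methylbenzoate
Conditions: NaH, MOMCl, DMF, 0 °C to rt
Reagents that add atoms: chloromethyl methyl ether (MOMCl), COCCl
Why: Williamson-type O-alkylation: NaH turns the chelated phenol into its phenoxide, which displaces chloride from the highly reactive chloromethyl ether, and the tert-butyl ester is inert to base of this kind.

Step 3
Reactants: 3 tert-butyl 2-(methoxymethoxy)-6-methylbenzoate, 4 1-iodobutane
Product: 6 tert-butyl 2-(methoxymethoxy)-6-pentylbenzoate, via benzylic lithium species 5 (not isolated)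
Conditions: LiN(iPr)2 (1.15 equiv), THF, −78 °C; then 4, DMPU, −78 °C to −20 °C
Reagents that add atoms: none
Why: Lateral lithiation of an ortho-toluate followed by SN2 alkylation: the ortho ester makes the methyl protons the most acidic in 3, the bulk of the tert-butyl group keeps both the amide base and anion 5 away from the carbonyl, and the primary iodide supplies the four carbons that extend methyl to pentyl.

Step 4
Reactants: 6 tert-butyl 2-(methoxymethoxy)-6-pentylbenzoate, 7 bis(pinacolato)diboron
Product: 9 [4-(tert-butoxycarbonyl)-3-(methoxymethoxy)-5-pentylphenyl]boronic acid, via pinacol boronate 8 (not isolated)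
Conditions: [Ir(OMe)(cod)]2 (1.5 mol %), 4,4'-di-tert-butyl-2,2'-bipyridine (3 mol %), THF, 80 °C; concentrate; then NaIO4, NH4OAc, acetone/H2O, rt
Reagents that add atoms: water, O
Why: Sterically controlled iridium-catalysed aromatic C-H borylation, followed in the same flask by oxidative cleavage of the pinacol ester: of the three ring C-H bonds only C4-H has no ortho substituent, and buffered periodate removes pinacol near neutral pH, so the MOM ether and the tert-butyl ester should survive.

Step 5
Reactants: 10 1,3-dimethoxy-5-pentylbenzene
Product: 12 2,4-dimethoxy-6-pentylbenzaldehyde, via aryl iminium salt 11 (not isolated)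
Conditions: POCl3, DMF, 0 °C to 60 °C; then ice-water
Reagents that add atoms: N,N-dimethylformamide, CN(C)C=O; water, O
Why: Vilsmeier-Haack formylation: the chloroiminium ion attacks the position para to one methoxy group and ortho to the other rather than the more crowded site between both methoxy groups, and water hydrolyses iminium salt 11 to the aldehyde.

Step 6
Reactants: 12 2,4-dimethoxy-6-pentylbenzaldehyde
Product: 13 2,4-dimethoxy-6-pentylbenzoic acid
Conditions: NaClO2, NaH2PO4, 2-methyl-2-butene (excess), tBuOH/H2O, rt
Reagents that add atoms: sodium chlorite, [Na+].[O-]Cl=O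
Why: Pinnick oxidation: chlorous acid adds to the aldehyde and fragments to the acid, and the excess alkene traps hypochlorous acid before it can chlorinate the electron-rich ring.

Step 7
Reactants: 13 2,4-dimethoxy-6-pentylbenzoic acid, 9 [4-(tert-butoxycarbonyl)-3-(methoxymethoxy)-5-pentylphenyl]boronic acid (1.5 equiv)
Product: 14 tert-butyl 4-[(2,4-dimethoxy-6-pentylbenzoyl)oxy]-2-(methoxymethoxy)-6-pentylbenzoate
Conditions: Cu(OTf)2 (0.4 equiv), urea, 4 Å molecular sieves, EtOAc, dry air, 60 °C
Reagents that add atoms: none
Why: Exchange of triflate for the carboxylate of 13 gives a divalent copper carboxylate, the aryl group of 9 moves from boron to copper, and oxidation (disproportionation with a second divalent copper centre, air returning the monovalent copper to the divalent state) gives a trivalent aryl copper carboxylate whose reductive elimination forms the O-C4 bond. The closest known reaction type is the Chan-Lam O-arylation of arenecarboxylic acids with arylboronic acids, used here on new partners only. No ring is closed and no stereocentre is created. Site selectivity on ring B is secured by ipso substitution at the boron-bearing C4, whose two ortho positions (C3 and C5) carry hydrogen and leave transmetalation unhindered. Chemoselectivity is secured because the carboxyl group of 13 is the only free O-H nucleophile, the C2 phenol and C1 carboxyl of ring B being masked, and because the bond forms at the outlying carboxylate oxygen, away from the C2 methoxy and C6 pentyl groups that shield the ring A carbonyl carbon. Sieves and dry air hold back oxidative hydroxylation of 9, and urea together with the carboxylate buffers the triflic acid released from Cu(OTf)2, so the MOM ether and the tert-butyl ester should persist.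

Step 8
Reactants: 14 tert-butyl 4-[(2,4-dimethoxy-6-pentylbenzoyl)oxy]-2-(methoxymethoxy)-6-pentylbenzoate
Product: 15 4-[(2,4-dimethoxy-6-pentylbenzoyl)oxy]-2-hydroxy-6-pentylbenzoic acid
Conditions: TFA/CH2Cl2 (1:4), H2O (5 equiv), 0 °C to rt; co-evaporation with toluene below 30 °C
Reagents that add atoms: none
Why: Acidolysis: protonation releases the tert-butyl group as isobutene through alkyl-oxygen cleavage and hydrolyses the MOM acetal, with water steering every oxocarbenium ion to formaldehyde and methanol, while the aryl ester of the depside has no stabilised cation to lose and meets no nucleophile strong enough to attack it at or below room temperature.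

Compound list
1 | 2-hydroxy-6-methylbenzoic acid (6-methylsalicylic acid) | Cc1cccc(O)c1C(=O)O | starting material
2 | tert-butyl 2-hydroxy-6-methylbenzoate | Cc1cccc(O)c1C(=O)OC(C)(C)C | intermediate
3 | tert-butyl 2-(methoxymethoxy)-6-methylbenzoate | Cc1cccc(OCOC)c1C(=O)OC(C)(C)C | intermediate
4 | 1-iodobutane | CCCCI | starting material
5 | tert-butyl 2-(lithiomethyl)-6-(methoxymethoxy)benzoate | [Li]Cc1cccc(OCOC)c1C(=O)OC(C)(C)C | intermediate
6 | tert-butyl 2-(methoxymethoxy)-6-pentylbenzoate | CCCCCc1cccc(OCOC)c1C(=O)OC(C)(C)C | intermediate
7 | bis(pinacolato)diboron | CC1(C)OB(OC1(C)C)B1OC(C)(C)C(C)(C)O1 | starting material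
8 | tert-butyl 2-(methoxymethoxy)-6-pentyl-4-(4,4,5,5-tetramethyl-1,3,2-dioxaborolan-2-yl)benzoate | CCCCCc1cc(B2OC(C)(C)C(C)(C)O2)cc(OCOC)c1C(=O)OC(C)(C)C | intermediate
9 | [4-(tert-butoxycarbonyl)-3-(methoxymethoxy)-5-pentylphenyl]boronic acid | CCCCCc1cc(B(O)O)cc(OCOC)c1C(=O)OC(C)(C)C | intermediate
10 | 1,3-dimethoxy-5-pentylbenzene | CCCCCc1cc(OC)cc(OC)c1 | starting material
11 | N-[(2,4-dimethoxy-6-pentylphenyl)methylidene]-N-methylmethanaminium dichlorophosphate | CCCCCc1cc(OC)cc(OC)c1C=[N+](C)C.[O-]P(=O)(Cl)Cl | intermediate
12 | 2,4-dimethoxy-6-pentylbenzaldehyde | CCCCCc1cc(OC)cc(OC)c1C=O | intermediate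
13 | 2,4-dimethoxy-6-pentylbenzoic acid | CCCCCc1cc(OC)cc(OC)c1C(=O)O | intermediate
14 | tert-butyl 4-[(2,4-dimethoxy-6-pentylbenzoyl)oxy]-2-(methoxymethoxy)-6-pentylbenzoate | CCCCCc1cc(OC(=O)c2c(CCCCC)cc(OC)cc2OC)cc(OCOC)c1C(=O)OC(C)(C)C | intermediate
15 | 4-[(2,4-dimethoxy-6-pentylbenzoyl)oxy]-2-hydroxy-6-pentylbenzoic acid | CCCCCc1cc(OC(=O)c2c(CCCCC)cc(OC)cc2OC)cc(O)c1C(=O)O | target

Total step count: 8. Longest linear sequence: 6 steps (steps 1, 2, 3, 4, 7 and 8). The ring A branch (steps 5 and 6) joins at step 7.

Steps most likely to fail

First, step 7. Three things may go wrong: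
- Oxidative hydroxylation, protodeboronation and homocoupling of the boronic acid may outrun transfer of the aryl group to the copper carboxylate.
- The phenol formed by hydroxylation may then be arylated in turn.
- The Lewis acidic copper triflate may erode the MOM ether or the tert-butyl ester before coupling.

The fallback forms the acyl-oxygen bond instead of the aryl-oxygen bond. It sets out from 9, whose C-B bond is oxidised with aqueous H2O2 in THF at rt to tert-butyl 4-hydroxy-2-(methoxymethoxy)-6-pentylbenzoate F1. A Steglich esterification of F1 with 13 (DCC, DMAP, CH2Cl2, rt) follows. It is slower because of the two ortho groups of ring A but is established for depsides, and it comes back to the route at 14.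

Second, step 3. The benzylic anion may add to the ester of not yet deprotonated substrate. Capture by the unactivated primary iodide may be sluggish. Proton transfer between product and anion may lead to a second alkylation. The fallback moves C-C bond formation ahead of phenol protection and changes the nucleophile to a dianion. It sets out from 2, which is deprotonated twice with LiN(iPr)2 (2.2 equiv, THF, −78 °C). The phenoxide charge lowers the electrophilicity of the ester, and only the more reactive carbanion centre is alkylated by 4. This should give tert-butyl 2-hydroxy-6-pentylbenzoate F2. O-alkylation of F2 with NaH and MOMCl in DMF comes back to the route at 6.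

Third, step 8. The oxocarbenium ion from the MOM group may be captured intramolecularly by the neighbouring carboxyl group. Formaldehyde equivalents may attack the activated ring positions. Long acid exposure may promote protodecarboxylation of the salicylic acid. The fallback separates the two deprotections and binds the one-carbon unit to sulfur. It sets out from 14, which is treated briefly with ZnBr2 and propane-1-thiol in CH2Cl2 at 0 °C. The MOM group leaves as a dithioacetal, and tert-butyl 4-[(2,4-dimethoxy-6-pentylbenzoyl)oxy]-2-hydroxy-6-pentylbenzoate F3 results. A short exposure of F3 to TFA in CH2Cl2 at 0 °C, now free of any formaldehyde source, comes back to the route at 15.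

Further compounds
F1 | step 7 | tert-butyl 4-hydroxy-2-(methoxymethoxy)-6-pentylbenzoate | CCCCCc1cc(O)cc(OCOC)c1C(=O)OC(C)(C)C
F2 | step 3 | tert-butyl 2-hydroxy-6-pentylbenzoate | CCCCCc1cccc(O)c1C(=O)OC(C)(C)C
F3 | step 8 | tert-butyl 4-[(2,4-dimethoxy-6-pentylbenzoyl)oxy]-2-hydroxy-6-pentylbenzoate | CCCCCc1cc(OC(=O)c2c(CCCCC)cc(OC)cc2OC)cc(O)c1C(=O)OC(C)(C)C
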